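All runs were computed for an exercise, noise included.

The birch run, at −35 °C, lost target after its early peak and stood at 3.3% at its last reading. That fall made me ask what the larch flask should get next: more warmth, more reagent or more time.

| setting | larch | birch | flask |
|---|---|---|---|
| solid substrate | 0.20 M | 0.20 M | 0.20 M |
| reagent | 0.95 equiv | 0.64 equiv | 0.950 equiv |
| temperature | −20 °C | −35 °C | −20 °C |
| remark | the very flask that is asked about, followed so far | run made earlier |  |
| time |  |  | 4.0 h |

- larch (time / h: target / %): 0.250: 13.3; 0.833: 15.5; 1.33: 16.6; 2.50: 16.5; 3.00: 16.3
- birch (time / h: target / %): 0.500: 7.4; 0.833: 8.2; 2.00: 6.2; 3.00: 4.2; 6.00: 3.3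

(scatter of a reading: 0.5 percentage points)

- red: at 4.0 h raise the temperature by 15 K, then wait 8.0 h
- amber: at 4.0 h add reagent, 100% of the amount charged, then wait 8.0 h
- teal: change nothing and wait 8.0 h more

- the volume of additions can be left aside
- at the start none of the solid substrate is in solution
- a reading or a percentage of target counts all its forms, free or not

- target, in percent of the solid substrate first charged, at 4.0 h
- the option that brings most further target ("none" if no option brings more than 2 percentage points) (red / amber / teal / none)
- target present, in percent of the solid substrate first charged, after amber
- target present, in percent of the solid substrate first charged, after teal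

From 1.33 h on, the larch readings stayed flat within the scatter of 0.5 percentage points, so I took their mean as the late level of target and divided it by the reagent charged:

late level, larch = 16.5%

return, larch = 0.173

return, birch = 0.0516

I called this the reagent return, the target standing late in a run per equivalent of reagent charged. The larch return was higher than the birch return, by a factor of 3.36, with larch at −20 °C against −35 °C for birch. Since the return divides out the difference in reagent, I put red first. The flat readings gave teal no gain, and I expected the larch flask to hold about 16.5% at 4.0 h. For amber, a constant return would give 32.9%, but that needed substrate still present, and the readings could not show whether any was. I left amber open.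

The forecast gave 16.2% now, 9% after amber, 16% after teal and none as best, holding that "Waiting or warming has nothing left to drive it".

The simulation gave 16.1% now, 16.1% after amber and 16.1% after teal, with red as best at a gain of 8.1 points.

    reagent ⇌ dormant form (K = 4.30, k = 0.0320 min⁻¹, Ea = 81.0 kJ mol⁻¹, ΔH = 2.00 kJ mol⁻¹)
    target ⇌ isomer of the product (K = 0.680, k = 0.120 min⁻¹, Ea = 77.0 kJ mol⁻¹, ΔH = −61.0 kJ mol⁻¹)
    solid substrate ⇌ dissolved substrate, rate k3*(cs3 - [dissolved substrate]) while solid is left; crystals form when [dissolved substrate] > cs3 (solubility = 0.0780 M, k = 0.230 min⁻¹)
    dissolved substrate + reagent → target (k = 0.730 M⁻¹ min⁻¹, Ea = 62.0 kJ mol⁻¹)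
    2 dissolved substrate → side product (k = 4.40 M⁻¹ min⁻¹, Ea = 46.0 kJ mol⁻¹)
    crystals ⇌ target, rate k6*(cs6 - [target]) while solid is left; crystals form when [target] > cs6 (solubility = 42.0 mM, k = 14.0 min⁻¹)
    (constants at −20 °C)

In the larch flask at 4.00 h, solid substrate stood at 0% and dissolved substrate at 0.0112%, while reagent stood at 14% of its charge, so the substrate was the limiting reagent, and amber's return fell to 0.0845. Red raised the return to 0.254 from the same flask, which held 10.9% of isomer of the product. Part of the reason is the turning of target into that isomer, both ways: with it struck out, red's gain falls from 8.1 points to 0.011 points.

For the neighbour flask charged with 3.80 equiv of reagent from the start, the larch return gives 65.9%. The computed flask holds 54.2%, all forms of target counted, a return of 0.143.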